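The closed, stirred, isothermal vessel sets three consumers on the electrophile at once, and this is what it holds:

    electrophile + nucleophile → acid + target + leaving group (k1 = 0.36 L mol⁻¹ s⁻¹)
    protonated nucleophile ⇌ nucleophile + acid, settled at all times (K2 = 7.9 × 10⁻⁹ M)
    buffer acid ⇌ buffer base + acid, settled at all times (K3 = 7.9 × 10⁻⁹ M)
    electrophile + protic impurity → quenched substrate (k4 = 1.3 L mol⁻¹ s⁻¹)
    electrophile ⇌ dormant form (K5 = 21, k5 = 0.017 s⁻¹)

electrophile 20 mM; nucleophile 1.80 equiv; buffer base 0.500 equiv; buffer acid 0.300 equiv; protic impurity 10.0 mM; time 1.5 min

- acid is the free proton; pH is minus the decimal logarithm of its molar concentration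
- what has gone from electrophile into another species counts as reacted, even if it can come back
- run time (flask): 1.5 min

- part of the electrophile that has reacted at 1.5 min
- pH of the solution at 1.5 min

- In reply to the request for a quick number, the reckoning goes in powers of ten. Because the two acid-base pairs have equal constants, the protons of the buffer acid spread evenly, and [nucleophile] starts at 31.8 mM.
- The pseudo-first-order constant k1[nucleophile] + k4[protic impurity] + k5 starts at 0.0415 s⁻¹. Divided in that proportion, the electrophile charge costs 5.53 mM of nucleophile through target and 6.27 mM of protic impurity.
- Each target takes one nucleophile, and because the two pairs have equal constants its acid divides between them in proportion to their pools, a fraction 0.692 going onto nucleophile. Halfway through these losses, [nucleophile] is near 27.2 mM and [protic impurity] near 6.86 mM. The constant then reads 0.0357 s⁻¹, and the return from the dormant form, at 8.10 × 10⁻⁴ s⁻¹, is dropped as far slower.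
- That gives 64.4 s for the decade time, the time in which the electrophile loses one power of ten.
- The run spans 1.40 decades, so 4.02% remains and 96.0% has reacted. The acid rises enough to lower the pH by 0.403.
- The forecast gives 94% (91% to 97%) and pH 8.6 (8.5 to 8.7), on the ground that “The electrophile is lost through three comparable channels”. Its conversion lies below this reckoning, inside its own range.
- The simulation gives 94.5% reacted and pH 8.60.
- At 1.50 min the flask sends electrophile into the dormant form 2.0 times as fast as into target, forward step alone. The flask therefore holds 43.1% dormant form beside 26.3% target and 25.0% quenched substrate, so its 94.5% conversion is no yield.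
- The neighbour flask read at 50 s spans 0.776 decades, which gives 16.8% electrophile left. Its computed reading is 17% left, 82.7% reacted.

The constants used here are assumed; the run is a simulation.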